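**Retrosynthetic overview**

1. Gericudranin D is a (2R,3R)-2,3-trans-dihydroflavonol. The plan rests on ring A: C4a is the only unsubstituted carbon of the O1-linked 6,8-dibenzylphloroglucinol ring and lies ortho to O1 and O5 and para to O7. The C4–C4a bond is therefore made last, by intramolecular Friedel–Crafts acylation of an acid tethered through O1–C2–C3; ring C is the only ring formed, rings A and B are bought.
2. The acid 14 is cut at O1–C2: the ring A phenol 6 displaces, with Mitsunobu inversion, the benzylic hydroxyl of the (2R,3S)-diol ester 11, which comes from asymmetric dihydroxylation of cinnamate 10.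
3. Phenol 6 comes from methyl 2,4,6-trihydroxybenzoate. The ester carbon blocks the future C4a during double C-benzylation and, by chelation, keeps only the future O1 hydroxyl free during O-benzylation; it is then removed by hydrolysis and decarboxylation.
4. All six protecting groups are benzyl ethers or benzyl carbonates, so one hydrogenolysis ends the route; the carbonates on O3 and O4' also deactivate the acid-sensitive positions.

Key step: step 10

Remark on the chemistry: the SMILES is read as the (2R,3R)-trans isomer; C2 and C3 of the open-chain esters and acids become C3 and C2 of the chromanone, and both descriptors stay (R). Methyl 2,4,6-trihydroxybenzoate, 4-hydroxybenzaldehyde and the Wittig ylide 9 are taken as commercial starting materials.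

**Route**

Step 1
Reactants: 1 methyl 2,4,6-trihydroxybenzoate; 2 4-(benzyloxy)benzyl alcohol (2.2 equiv)
Product: 3 methyl 3,5-bis[4-(benzyloxy)benzyl]-2,4,6-trihydroxybenzoate
Conditions: TsOH·H2O (10 mol %), 1,4-dioxane, 60 °C, slow addition of 2
Reagents that add atoms: none
Why: Friedel–Crafts benzylation, in which the acid ionises the 4-alkoxybenzylic alcohol to a stabilised cation that alkylates the two free ring carbons, while the ester carbon blocks the third position so that C-alkylation should stop at two.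

Step 2
Reactants: 3 methyl 3,5-bis[4-(benzyloxy)benzyl]-2,4,6-trihydroxybenzoate
Product: 4 methyl 4,6-bis(benzyloxy)-3,5-bis[4-(benzyloxy)benzyl]-2-hydroxybenzoate
Conditions: BnBr (2.1 equiv), K2CO3, DMF, 25 °C
Reagents that add atoms: benzyl bromide, BrCc1ccccc1
Why: Williamson etherification, in which the unchelated 4-OH (para to the ester, most acidic) and one ortho hydroxyl are benzylated, while the last hydroxyl stays hydrogen-bonded to the ester carbonyl and should remain free, as is usual for 2-hydroxy-4,6-dialkoxyaryl carbonyl compounds.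

Step 3
Reactants: 4 methyl 4,6-bis(benzyloxy)-3,5-bis[4-(benzyloxy)benzyl]-2-hydroxybenzoate
Product: 6 3,5-bis(benzyloxy)-2,4-bis[4-(benzyloxy)benzyl]phenol, via salicylic acid 5 (not isolated)
Conditions: KOH, DMSO/H2O, 110 °C, argon; then 2 M HCl, 1,4-dioxane, 70 °C
Reagents that add atoms: none
Why: Saponification of the hindered salicylate followed by protodecarboxylation of the electron-rich 2-hydroxy-4,6-dialkoxybenzoic acid (ipso protonation, loss of CO2), which frees the ring carbon next to the only phenolic hydroxyl.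

Step 4
Reactants: 7 4-hydroxybenzaldehyde
Product: 8 benzyl 4-formylphenyl carbonate
Conditions: CbzCl, Et3N, CH2Cl2, 0 °C
Reagents that add atoms: benzyl chloroformate, O=C(Cl)OCc1ccccc1
Why: O-acylation of the phenol by the chloroformate gives an aryl benzyl carbonate, an electron-withdrawing protecting group that hydrogenolysis removes at the end.

Step 5
Reactants: 8 benzyl 4-formylphenyl carbonate; 9 tert-butyl (triphenylphosphoranylidene)acetate
Product: 10 tert-butyl (E)-3-[4-(benzyloxycarbonyloxy)phenyl]prop-2-enoate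
Conditions: CH2Cl2, 25 °C
Reagents that add atoms: none
Why: Wittig olefination with a stabilised ylide, which should give the (E)-cinnamate under neutral conditions that leave the aryl carbonate intact.

Step 6
Reactants: 10 tert-butyl (E)-3-[4-(benzyloxycarbonyloxy)phenyl]prop-2-enoate
Product: 11 tert-butyl (2R,3S)-3-[4-(benzyloxycarbonyloxy)phenyl]-2,3-dihydroxypropanoate
Conditions: K2OsO2(OH)4 (0.5 mol %), (DHQ)2PHAL (1 mol %), NMO, t-BuOH/H2O, 20 °C
Reagents that add atoms: 4-methylmorpholine N-oxide, C[N+]1([O-])CCOCC1; water, O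
Why: Sharpless asymmetric dihydroxylation in its N-oxide variant (no carbonate base, so the aryl carbonate should survive), in which syn addition to the (E)-alkene from the face selected by the dihydroquinine ligand (DHQ)2PHAL should set C2 as (R) and C3 as (S).

Step 7
Reactants: 11 tert-butyl (2R,3S)-3-[4-(benzyloxycarbonyloxy)phenyl]-2,3-dihydroxypropanoate (1.3 equiv); 6 3,5-bis(benzyloxy)-2,4-bis[4-(benzyloxy)benzyl]phenol
Product: 12 tert-butyl (2R,3R)-3-{3,5-bis(benzyloxy)-2,4-bis[4-(benzyloxy)benzyl]phenoxy}-3-[4-(benzyloxycarbonyloxy)phenyl]-2-hydroxypropanoate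
Conditions: PPh3, DIAD, toluene, 0 → 25 °C
Reagents that add atoms: none
Why: Mitsunobu etherification, in which syn-2,3-dihydroxy esters are known to react at the β-carbinol (here also benzylic) while the more acidic α-hydroxyl stays free, and displacement by the phenol with inversion should turn (3S) into (3R) with C2 untouched.

Step 8
Reactants: 12 tert-butyl (2R,3R)-3-{3,5-bis(benzyloxy)-2,4-bis[4-(benzyloxy)benzyl]phenoxy}-3-[4-(benzyloxycarbonyloxy)phenyl]-2-hydroxypropanoate
Product: 13 tert-butyl (2R,3R)-2-(benzyloxycarbonyloxy)-3-{3,5-bis(benzyloxy)-2,4-bis[4-(benzyloxy)benzyl]phenoxy}-3-[4-(benzyloxycarbonyloxy)phenyl]propanoate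
Conditions: CbzCl, DMAP, CH2Cl2, 0 → 25 °C
Reagents that add atoms: benzyl chloroformate, O=C(Cl)OCc1ccccc1
Why: DMAP-mediated acylation of the secondary α-hydroxyl to its benzyl carbonate, with a base too weak to cause β-elimination of the aryloxy group.

Step 9
Reactants: 13 tert-butyl (2R,3R)-2-(benzyloxycarbonyloxy)-3-{3,5-bis(benzyloxy)-2,4-bis[4-(benzyloxy)benzyl]phenoxy}-3-[4-(benzyloxycarbonyloxy)phenyl]propanoate
Product: 14 (2R,3R)-2-(benzyloxycarbonyloxy)-3-{3,5-bis(benzyloxy)-2,4-bis[4-(benzyloxy)benzyl]phenoxy}-3-[4-(benzyloxycarbonyloxy)phenyl]propanoic acid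
Conditions: CF3CO2H/CH2Cl2 (1:4), 0 → 25 °C
Reagents that add atoms: none
Why: Acidolysis of the tert-butyl ester with loss of 2-methylpropene, under which benzyl ethers and benzyl carbonates are stable, the benzylic C–O bond is kept from ionising by the carbonate on ring B and the two neighbouring acyl groups, and the free ring A carbon, flanked by two alkoxy groups, is too hindered for tert-butylation.

Step 10
Reactants: 14 (2R,3R)-2-(benzyloxycarbonyloxy)-3-{3,5-bis(benzyloxy)-2,4-bis[4-(benzyloxy)benzyl]phenoxy}-3-[4-(benzyloxycarbonyloxy)phenyl]propanoic acid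
Product: 16 (2R,3R)-5,7-bis(benzyloxy)-6,8-bis[4-(benzyloxy)benzyl]-3-(benzyloxycarbonyloxy)-2-[4-(benzyloxycarbonyloxy)phenyl]chroman-4-one, via mixed trifluoroacetic anhydride 15 (not isolated)
Conditions: (CF3CO)2O (2 equiv), CH2Cl2, 0 → 25 °C; aq. NaHCO3 work-up
Reagents that add atoms: none
Why: The acid is converted by (CF3CO)2O into the mixed anhydride 15, whose acyl carbon is attacked by the only unsubstituted carbon of ring A (the future C4a, ortho to O1 and O5, para to O7); loss of trifluoroacetate and rearomatisation give the aryl ketone, the closest known reaction type being the trifluoroacetic anhydride-mediated intramolecular Friedel–Crafts acylation of 3-aryloxypropanoic acids to chroman-4-ones. Ring C closes in a 6-exo-trig mode at the acyl carbon, and C4–C4a is the only skeletal bond formed. No stereocentre is created: C2 and C3 keep the (R,R) configuration from steps 6 and 7, because the medium contains no base (no ketene from 15, no enolisation at C3) and because the carbonate on ring B and the adjacent acyl groups disfavour ionisation of the benzylic C2–O1 bond. The selectivity needed is regiochemical and is secured by the substrate, since every other ring A carbon is substituted and closure onto a pendant benzyl ring would need a medium ring. A carbonate, not an ether, is placed on O3 so that the activated acyl carbon is not prone to lose CO to an oxocarbenium ion.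

Step 11
Reactants: 16 (2R,3R)-5,7-bis(benzyloxy)-6,8-bis[4-(benzyloxy)benzyl]-3-(benzyloxycarbonyloxy)-2-[4-(benzyloxycarbonyloxy)phenyl]chroman-4-one
Product: 17 gericudranin D
Conditions: H2 (1 atm), Pd/C (10 % Pd on carbon), EtOAc/MeOH, 25 °C
Reagents that add atoms: none
Why: Catalytic hydrogenolysis cleaves the four benzyl ethers and the two benzyl carbonates (the carbonic half-esters lose CO2) under neutral conditions, so the base-sensitive trans-dihydroflavonol should be released without epimerisation at C2 or C3.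

**Compound list**

1 | methyl 2,4,6-trihydroxybenzoate | COC(=O)c1c(O)cc(O)cc1O | starting material
2 | 4-(benzyloxy)benzyl alcohol | OCc1ccc(OCc2ccccc2)cc1 | starting material
3 | methyl 3,5-bis[4-(benzyloxy)benzyl]-2,4,6-trihydroxybenzoate | COC(=O)c1c(O)c(Cc2ccc(OCc3ccccc3)cc2)c(O)c(Cc2ccc(OCc3ccccc3)cc2)c1O | intermediate
4 | methyl 4,6-bis(benzyloxy)-3,5-bis[4-(benzyloxy)benzyl]-2-hydroxybenzoate | COC(=O)c1c(O)c(Cc2ccc(OCc3ccccc3)cc2)c(OCc2ccccc2)c(Cc2ccc(OCc3ccccc3)cc2)c1OCc1ccccc1 | intermediate
5 | 4,6-bis(benzyloxy)-3,5-bis[4-(benzyloxy)benzyl]-2-hydroxybenzoic acid | OC(=O)c1c(O)c(Cc2ccc(OCc3ccccc3)cc2)c(OCc2ccccc2)c(Cc2ccc(OCc3ccccc3)cc2)c1OCc1ccccc1 | intermediate (not isolated)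
6 | 3,5-bis(benzyloxy)-2,4-bis[4-(benzyloxy)benzyl]phenol | Oc1cc(OCc2ccccc2)c(Cc2ccc(OCc3ccccc3)cc2)c(OCc2ccccc2)c1Cc1ccc(OCc2ccccc2)cc1 | intermediate
7 | 4-hydroxybenzaldehyde | O=Cc1ccc(O)cc1 | starting material
8 | benzyl 4-formylphenyl carbonate | O=Cc1ccc(OC(=O)OCc2ccccc2)cc1 | intermediate
9 | tert-butyl (triphenylphosphoranylidene)acetate | CC(C)(C)OC(=O)C=P(c1ccccc1)(c1ccccc1)c1ccccc1 | starting material
10 | tert-butyl (E)-3-[4-(benzyloxycarbonyloxy)phenyl]prop-2-enoate | CC(C)(C)OC(=O)/C=C/c1ccc(OC(=O)OCc2ccccc2)cc1 | intermediate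
11 | tert-butyl (2R,3S)-3-[4-(benzyloxycarbonyloxy)phenyl]-2,3-dihydroxypropanoate | CC(C)(C)OC(=O)[C@H](O)[C@@H](O)c1ccc(OC(=O)OCc2ccccc2)cc1 | intermediate
12 | tert-butyl (2R,3R)-3-{3,5-bis(benzyloxy)-2,4-bis[4-(benzyloxy)benzyl]phenoxy}-3-[4-(benzyloxycarbonyloxy)phenyl]-2-hydroxypropanoate | CC(C)(C)OC(=O)[C@H](O)[C@H](Oc1cc(OCc2ccccc2)c(Cc2ccc(OCc3ccccc3)cc2)c(OCc2ccccc2)c1Cc1ccc(OCc2ccccc2)cc1)c1ccc(OC(=O)OCc2ccccc2)cc1 | intermediate
13 | tert-butyl (2R,3R)-2-(benzyloxycarbonyloxy)-3-{3,5-bis(benzyloxy)-2,4-bis[4-(benzyloxy)benzyl]phenoxy}-3-[4-(benzyloxycarbonyloxy)phenyl]propanoate | CC(C)(C)OC(=O)[C@H](OC(=O)OCc1ccccc1)[C@H](Oc1cc(OCc2ccccc2)c(Cc2ccc(OCc3ccccc3)cc2)c(OCc2ccccc2)c1Cc1ccc(OCc2ccccc2)cc1)c1ccc(OC(=O)OCc2ccccc2)cc1 | intermediate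
14 | (2R,3R)-2-(benzyloxycarbonyloxy)-3-{3,5-bis(benzyloxy)-2,4-bis[4-(benzyloxy)benzyl]phenoxy}-3-[4-(benzyloxycarbonyloxy)phenyl]propanoic acid | OC(=O)[C@H](OC(=O)OCc1ccccc1)[C@H](Oc1cc(OCc2ccccc2)c(Cc2ccc(OCc3ccccc3)cc2)c(OCc2ccccc2)c1Cc1ccc(OCc2ccccc2)cc1)c1ccc(OC(=O)OCc2ccccc2)cc1 | intermediate (key-step precursor)
15 | mixed anhydride of 14 with trifluoroacetic acid | O=C(OC(=O)C(F)(F)F)[C@H](OC(=O)OCc1ccccc1)[C@H](Oc1cc(OCc2ccccc2)c(Cc2ccc(OCc3ccccc3)cc2)c(OCc2ccccc2)c1Cc1ccc(OCc2ccccc2)cc1)c1ccc(OC(=O)OCc2ccccc2)cc1 | intermediate (not isolated)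
16 | (2R,3R)-5,7-bis(benzyloxy)-6,8-bis[4-(benzyloxy)benzyl]-3-(benzyloxycarbonyloxy)-2-[4-(benzyloxycarbonyloxy)phenyl]chroman-4-one | O=C1c2c(OCc3ccccc3)c(Cc3ccc(OCc4ccccc4)cc3)c(OCc3ccccc3)c(Cc3ccc(OCc4ccccc4)cc3)c2O[C@H](c2ccc(OC(=O)OCc3ccccc3)cc2)[C@H]1OC(=O)OCc1ccccc1 | intermediate (key-step product)
17 | gericudranin D | O=C1c2c(O)c(Cc3ccc(O)cc3)c(O)c(Cc3ccc(O)cc3)c2O[C@H](c2ccc(O)cc2)[C@H]1O | target

**Step count and risk**

Total step count: 11. Longest linear sequence: 8 steps (steps 1–3 or 4–6, then 7–11).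

Steps most likely to fail:

1. Step 10. The free ring A carbon may be trifluoroacetylated by the reagent in competition with ring closure. The acid set free may also strip or shift benzyl groups on the ring A oxygens, or remove the benzyl group of the O3 carbonate through neighbouring-group attack on the activated acyl carbon. The fallback sets out from 14 and avoids both the Brønsted acid and the trifluoroacetylating agent. 1-Chloro-N,N,2-trimethylprop-1-en-1-amine in CH2Cl2 at 0 °C should give, under neutral conditions, (2R,3R)-2-(benzyloxycarbonyloxy)-3-{3,5-bis(benzyloxy)-2,4-bis[4-(benzyloxy)benzyl]phenoxy}-3-[4-(benzyloxycarbonyloxy)phenyl]propanoyl chloride F1. AgOSO2CF3 with 2,6-di-tert-butyl-4-methylpyridine in CH2Cl2 at −40 °C should then exchange chloride for triflate to give the acyl trifluoromethanesulfonate F2. F2 should acylate the free ring carbon in a buffered, aprotic medium and so rejoin the route at 16.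

2. Step 7. The wrong hydroxyl may be activated, the activated diol may close to an epoxide, elimination to the enol ester may occur, and partial ionisation at the benzylic carbon would erode the inversion; the bulky, weakly acidic phenol may also react slowly. The fallback sets out from 10 and 6 and fixes the regiochemistry through an epoxide. Asymmetric epoxidation of 10 with the dioxirane from the L-sorbose-derived enantiomer of the fructose diacetate ketone catalyst and KHSO5 (as 2KHSO5·KHSO4·K2SO4), in NaHCO3-buffered MeCN/H2O at 0 °C, should give tert-butyl (2R,3S)-3-[4-(benzyloxycarbonyloxy)phenyl]oxirane-2-carboxylate F3. Phenol 6 with catalytic Cs2CO3 in DMF at 40 °C should open F3 at the benzylic carbon (SN2, inversion; glycidic esters are attacked at C3), which gives 12 and rejoins the route there.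

3. Step 1. The benzylic cation may be consumed by self-condensation of the alcohol, the second alkylation of the ester-deactivated ring may stall, and transient O-benzylation may not revert. The fallback sets out from 1 and moves the alkylation to the anionic manifold. Compound 1 is deprotonated with KOH in H2O/MeOH at 0 °C and treated with 4-(benzyloxy)benzyl chloride (2 equiv), so that the phloroglucinate carbons, not a cation, form the two C–C bonds (C-alkylation of phloroglucinol anions in protic media). The product is 3 itself, where the route is rejoined; no compound outside the list is made (F0).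

Further compounds
F1 | step 10 | (2R,3R)-2-(benzyloxycarbonyloxy)-3-{3,5-bis(benzyloxy)-2,4-bis[4-(benzyloxy)benzyl]phenoxy}-3-[4-(benzyloxycarbonyloxy)phenyl]propanoyl chloride | ClC(=O)[C@H](OC(=O)OCc1ccccc1)[C@H](Oc1cc(OCc2ccccc2)c(Cc2ccc(OCc3ccccc3)cc2)c(OCc2ccccc2)c1Cc1ccc(OCc2ccccc2)cc1)c1ccc(OC(=O)OCc2ccccc2)cc1
F2 | step 10 | mixed anhydride of 14 with trifluoromethanesulfonic acid (acyl triflate) | O=C(OS(=O)(=O)C(F)(F)F)[C@H](OC(=O)OCc1ccccc1)[C@H](Oc1cc(OCc2ccccc2)c(Cc2ccc(OCc3ccccc3)cc2)c(OCc2ccccc2)c1Cc1ccc(OCc2ccccc2)cc1)c1ccc(OC(=O)OCc2ccccc2)cc1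
F3 | step 7 | tert-butyl (2R,3S)-3-[4-(benzyloxycarbonyloxy)phenyl]oxirane-2-carboxylate | CC(C)(C)OC(=O)[C@@H]1O[C@H]1c1ccc(OC(=O)OCc2ccccc2)cc1
F0 | step 1 | none | none
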